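**Strategy.** Ring B (isobenzofuranone numbering) is disconnected across C4–C3a and C7–C7a. Its C7–OH and C5–OMe are meta on a benzene that carries the lactol carbons C1 and C3 on the adjacent pair C7a/C3a, C6–CH2O between the two oxygens and an unsubstituted C4: the pattern of a 1,1,3-trioxygenated diene plus an alkynoate. One Diels–Alder/aromatisation operation therefore builds the fully substituted ring B, with C1 as an ester and C3 as an acetal. The precursor is a vinylketene silyl acetal carrying C6–CH2O as a silyl ether, paired with methyl 4,4-diethoxybut-2-ynoate. Ring A is attached by Mitsunobu esterification; the labile lactol stereocentre C3 is set last by lipase acyl transfer.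

Key step: step 6

Numbering: ring B is numbered as an isobenzofuran-1(3H)-one (C1 lactone carbonyl, O2, C3 lactol carbon, C3a, C4–H, C5–OMe, C6–CH2O, C7–OH, C7a). Ring A is the 2-hydroxy-4-methoxy-3,6-dimethylbenzoyl unit.

Assumption: C3 is a pseudo-acid (lactol) carbon that can racemise through the ring-opened formyl acid. It is taken to hold its configuration only in neutral, aprotic, cold media, so it is set in the last two steps and the product is isolated under such conditions.

Design choices:
- The C6 hydroxymethyl group is carried as a TBDPS ether. It is a poor leaving group at the dienolate stage, survives acid and methanolic base, and is removed by buffered fluoride, so no oxidative debenzylation has to be run beside a free phenol on an electron-rich ring.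
- The 2-substituted acetoacetate is made by Claisen acylation, which avoids O- versus C-alkylation with a chloromethyl ether.
- The ynoate carries a methyl ester and a diethyl acetal, so C1 and C3 arrive at the right oxidation levels and methanolic work-up cannot scramble the ester.

**Route**

Step 1
Reactants: 1 methyl 3-hydroxypropanoate
Product: 2 methyl 3-[(tert-butyldiphenylsilyl)oxy]propanoate
Conditions: TBDPSCl, imidazole, CH2Cl2, 0 °C → rt
Reagents that add atoms: tert-butyl(chloro)diphenylsilane, CC(C)(C)[Si](Cl)(c1ccccc1)c1ccccc1
Why: Silylation of the primary alcohol through the N-silylimidazolium ion is routine, and the bulky TBDPS ether is chosen because it should withstand the acid of step 3 and the bases of steps 4 and 6.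

Step 2
Reactants: 2 methyl 3-[(tert-butyldiphenylsilyl)oxy]propanoate
Product: 3 methyl 2-{[(tert-butyldiphenylsilyl)oxy]methyl}-3-oxobutanoate
Conditions: LiN(iPr)2, THF, −78 °C; AcCl (0.5 equiv), −78 °C; AcOH
Reagents that add atoms: acetyl chloride, CC(=O)Cl
Why: Crossed Claisen C-acylation of the lithium ester enolate, run with the enolate in two-fold excess so that the second equivalent takes up the acidic proton of the β-keto ester (ester 2 is recovered) and kept at −78 °C so that the β-silyloxy enolate does not eliminate; the new α-stereocentre is racemic and disappears in step 3.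

Step 3
Reactants: 3 methyl 2-{[(tert-butyldiphenylsilyl)oxy]methyl}-3-oxobutanoate
Product: 5 methyl (2E/Z)-2-{[(tert-butyldiphenylsilyl)oxy]methyl}-3-methoxybut-2-enoate, via dimethyl ketal 4 (not isolated)
Conditions: HC(OMe)3, TsOH (cat.), MeOH, rt; then toluene, 80 °C
Reagents that add atoms: trimethyl orthoformate, COC(OC)OC
Why: Acid-catalysed ketalisation with the orthoformate as dehydrating methyl donor, followed by thermal loss of methanol from ketal 4, is the usual enol-ether synthesis for 2-substituted acetoacetates, and the alkene geometry (or any β,γ-isomer) is irrelevant because all isomers converge on one dienolate in step 4.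

Step 4
Reactants: 5 methyl (2E/Z)-2-{[(tert-butyldiphenylsilyl)oxy]methyl}-3-methoxybut-2-enoate
Product: 6 2-{[(tert-butyldiphenylsilyl)oxy]methyl}-1,3-dimethoxy-1-(trimethylsilyloxy)buta-1,3-diene
Conditions: LiN(iPr)2, THF, −78 °C; Me3SiCl, −78 → 0 °C
Reagents that add atoms: chlorotrimethylsilane, C[Si](C)(C)Cl
Why: Kinetic γ-deprotonation gives the extended lithium dienolate, which the hard electrophile Me3SiCl traps on oxygen to give the vinylketene silyl acetal (standard synthesis of 1,1,3-trioxygenated dienes); the short dienolate lifetime at −78 °C guards against β-elimination of the silyloxy group, and the moisture-sensitive diene is used crude.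

Step 5
Reactants: 7 3,3-diethoxyprop-1-yne
Product: 8 methyl 4,4-diethoxybut-2-ynoate
Conditions: n-BuLi, THF, −78 °C; ClCO2Me, −78 → 0 °C
Reagents that add atoms: methyl chloroformate, COC(=O)Cl
Why: Deprotonation of the terminal alkyne and C-acylation of the lithium acetylide with a chloroformate is a routine ynoate synthesis, and the acetal is inert to both reagents.

Step 6
Reactants: 6 2-{[(tert-butyldiphenylsilyl)oxy]methyl}-1,3-dimethoxy-1-(trimethylsilyloxy)buta-1,3-diene; 8 methyl 4,4-diethoxybut-2-ynoate
Product: 11 methyl 2-(diethoxymethyl)-6-hydroxy-4-methoxy-5-{[(tert-butyldiphenylsilyl)oxy]methyl}benzoate, via cyclohexadiene cycloadduct 9 (not isolated), via aryl trimethylsilyl ether 10 (not isolated)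
Conditions: toluene, 90 °C; then K2CO3 (cat.), MeOH, 0 °C
Reagents that add atoms: none
Why: The vinylketene acetal 6 (HOMO raised by three oxygen donors, largest coefficient at its CH2 terminus C4) and ynoate 8 (LUMO lowered by the ester, largest coefficient at the acetal-bearing β-carbon) should combine in a normal-demand, asynchronous Diels–Alder reaction in which C4–C3a bonding leads and C7–C7a follows. The closest known reaction type is the benzannulation of 1,1,3-trioxygenated butadienes with alkynoates to give resorcylates. Ring B is closed by this intermolecular [4+2] cycloaddition, which gives the cyclohexa-1,4-diene ketal 9; 1,4-elimination of methanol across C7/C4 aromatises it to silyl ether 10, and methanolysis of the aryl O–Si bond frees the C7 phenol. No stereocentre results, because the only sp3 stereocentre of 9 (C7) is lost on aromatisation. The step needs regioselectivity (C7–OH beside the ester-bearing C7a, C4–H beside the acetal-bearing C3a), which the matched polarisation of both partners secures, and loss of methanol rather than silanol, which the more basic methoxy oxygen favours and which base-mediated O–Si cleavage of any surviving ketal enforces. The diethyl acetal, the methyl ester (methanol cannot scramble it) and the TBDPS ether should be inert to the heat and to K2CO3 in methanol.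

Step 7
Reactants: 11 methyl 2-(diethoxymethyl)-6-hydroxy-4-methoxy-5-{[(tert-butyldiphenylsilyl)oxy]methyl}benzoate
Product: 12 methyl 2-(diethoxymethyl)-6-hydroxy-5-(hydroxymethyl)-4-methoxybenzoate
Conditions: Bu4NF, AcOH, THF, rt
Reagents that add atoms: none
Why: Fluoride-mediated Si–O cleavage of the primary TBDPS ether, buffered with acetic acid so that the phenol is not held as a phenoxide and the acetal sees no strong acid, should free only the C6 hydroxymethyl group.

Step 8
Reactants: 13 methyl 2,4-dihydroxy-3,6-dimethylbenzoate
Product: 14 methyl 2-hydroxy-4-methoxy-3,6-dimethylbenzoate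
Conditions: MeI (1.1 equiv), K2CO3, acetone, 40 °C
Reagents that add atoms: iodomethane, CI
Why: Williamson O-methylation is selective for the 4-hydroxyl because the 2-hydroxyl is locked in a hydrogen bond to the ester carbonyl and is much less acidic and nucleophilic.

Step 9
Reactants: 14 methyl 2-hydroxy-4-methoxy-3,6-dimethylbenzoate
Product: 15 2-hydroxy-4-methoxy-3,6-dimethylbenzoic acid
Conditions: KOH, H2O/DMSO, 80 °C; then HCl (aq.), 0 °C
Reagents that add atoms: potassium hydroxide, [K+].[OH-]
Why: Saponification of the di-ortho-substituted methyl ester needs hot concentrated hydroxide in a dipolar solvent, the aryl methyl ether is stable to it, and cold acidification avoids decarboxylation of the salicylic acid.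

Step 10
Reactants: 12 methyl 2-(diethoxymethyl)-6-hydroxy-5-(hydroxymethyl)-4-methoxybenzoate; 15 2-hydroxy-4-methoxy-3,6-dimethylbenzoic acid
Product: 16 methyl 2-(diethoxymethyl)-6-hydroxy-5-{[(2-hydroxy-4-methoxy-3,6-dimethylbenzoyl)oxy]methyl}-4-methoxybenzoate
Conditions: PPh3, DIAD, THF, 0 °C → rt
Reagents that add atoms: none
Why: Mitsunobu esterification, in which the alkoxyphosphonium ion of the primary benzylic alcohol is displaced at CH2 (no stereocentre) by the carboxylate of 15, the only partner acidic enough to protonate the betaine, so the hydrogen-bonded phenols stay free and the shielded acyl carbon of the di-ortho-substituted acid never has to be attacked.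

Step 11
Reactants: 16 methyl 2-(diethoxymethyl)-6-hydroxy-5-{[(2-hydroxy-4-methoxy-3,6-dimethylbenzoyl)oxy]methyl}-4-methoxybenzoate
Product: 18 racemic (3,7-dihydroxy-5-methoxy-1-oxo-1,3-dihydroisobenzofuran-6-yl)methyl 2-hydroxy-4-methoxy-3,6-dimethylbenzoate, via aldehyde ester 17 (not isolated)
Conditions: HCl (1 M aq.), THF, rt → 40 °C
Reagents that add atoms: water, O
Why: Dilute acid hydrolyses the aryl diethyl acetal to aldehyde 17, whose hydrate adds to the neighbouring ester carbonyl (5-exo-trig) and expels methanol (the acid-catalysed normal-ester to pseudo-acid isomerisation of 2-formylbenzoates, driven by excess water), while the hindered benzoate of ring A and its benzylic C–O bond, deactivated by the para formyl group, should survive; C3 forms racemic.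

Step 12
Reactants: 18 racemic (3,7-dihydroxy-5-methoxy-1-oxo-1,3-dihydroisobenzofuran-6-yl)methyl 2-hydroxy-4-methoxy-3,6-dimethylbenzoate
Product: 19 [(3R)-3-acetoxy-7-hydroxy-5-methoxy-1-oxo-1,3-dihydroisobenzofuran-6-yl]methyl 2-hydroxy-4-methoxy-3,6-dimethylbenzoate
Conditions: Burkholderia cepacia lipase (immobilised), isopropenyl acetate, Et3N (cat.), toluene, 35 °C
Reagents that add atoms: isopropenyl acetate, CC(=C)OC(C)=O
Why: Lipase-catalysed dynamic kinetic resolution of a cyclic acyl hemiacetal, in which the enantiomers of 18 interconvert through the ring-opened formyl acid (amine-assisted ring–chain tautomerism) while the enzyme irreversibly acetylates one of them; with the fused arene as the large and the ring oxygen as the small substituent, the empirical size rule for lipase acylation of secondary alcohols predicts the (R)-lactol as the fast-reacting enantiomer, so C3 is set under catalyst control (the sense is to be confirmed on the first run and the lipase chosen accordingly), and the hindered hydrogen-bonded phenols are not lipase substrates.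

Step 13
Reactants: 19 [(3R)-3-acetoxy-7-hydroxy-5-methoxy-1-oxo-1,3-dihydroisobenzofuran-6-yl]methyl 2-hydroxy-4-methoxy-3,6-dimethylbenzoate
Product: 20 [(3R)-3,7-dihydroxy-5-methoxy-1-oxo-1,3-dihydroisobenzofuran-6-yl]methyl 2-hydroxy-4-methoxy-3,6-dimethylbenzoate
Conditions: Burkholderia cepacia lipase (immobilised), n-BuOH, tert-butyl methyl ether, 0 °C
Reagents that add atoms: none
Why: Lipase-catalysed alcoholysis (transesterification to n-butanol) cleaves the acetyl C–O bond and not the C3–O bond, so the (R) configuration from step 12 is retained, the (R)-acetate is the matched substrate of the same enzyme, and the base-free, aprotic, cold medium should slow ring-opening of the liberated lactol; the hindered aryl ester and the lactone are not touched.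

**Compound list**

1 | methyl 3-hydroxypropanoate | COC(=O)CCO | starting material
2 | methyl 3-[(tert-butyldiphenylsilyl)oxy]propanoate | COC(=O)CCO[Si](c1ccccc1)(c1ccccc1)C(C)(C)C | intermediate
3 | methyl 2-{[(tert-butyldiphenylsilyl)oxy]methyl}-3-oxobutanoate (racemic) | COC(=O)C(CO[Si](c1ccccc1)(c1ccccc1)C(C)(C)C)C(C)=O | intermediate
4 | methyl 2-{[(tert-butyldiphenylsilyl)oxy]methyl}-3,3-dimethoxybutanoate (racemic, not isolated) | COC(=O)C(CO[Si](c1ccccc1)(c1ccccc1)C(C)(C)C)C(C)(OC)OC | intermediate
5 | methyl (2E/Z)-2-{[(tert-butyldiphenylsilyl)oxy]methyl}-3-methoxybut-2-enoate (mixture of alkene isomers) | COC(=O)C(CO[Si](c1ccccc1)(c1ccccc1)C(C)(C)C)=C(C)OC | intermediate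
6 | 2-{[(tert-butyldiphenylsilyl)oxy]methyl}-1,3-dimethoxy-1-(trimethylsilyloxy)buta-1,3-diene (ketene acetal geometry not defined) | C=C(OC)C(CO[Si](c1ccccc1)(c1ccccc1)C(C)(C)C)=C(OC)O[Si](C)(C)C | intermediate
7 | 3,3-diethoxyprop-1-yne | CCOC(OCC)C#C | starting material
8 | methyl 4,4-diethoxybut-2-ynoate | CCOC(OCC)C#CC(=O)OC | intermediate
9 | methyl 5-{[(tert-butyldiphenylsilyl)oxy]methyl}-2-(diethoxymethyl)-4,6-dimethoxy-6-(trimethylsilyloxy)cyclohexa-1,4-diene-1-carboxylate (racemic, not isolated) | COC(=O)C1=C(C(OCC)OCC)CC(OC)=C(CO[Si](c2ccccc2)(c2ccccc2)C(C)(C)C)C1(OC)O[Si](C)(C)C | intermediate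
10 | methyl 2-(diethoxymethyl)-4-methoxy-5-{[(tert-butyldiphenylsilyl)oxy]methyl}-6-(trimethylsilyloxy)benzoate (not isolated) | COC(=O)c1c(O[Si](C)(C)C)c(CO[Si](c2ccccc2)(c2ccccc2)C(C)(C)C)c(OC)cc1C(OCC)OCC | intermediate
11 | methyl 2-(diethoxymethyl)-6-hydroxy-4-methoxy-5-{[(tert-butyldiphenylsilyl)oxy]methyl}benzoate | COC(=O)c1c(O)c(CO[Si](c2ccccc2)(c2ccccc2)C(C)(C)C)c(OC)cc1C(OCC)OCC | intermediate
12 | methyl 2-(diethoxymethyl)-6-hydroxy-5-(hydroxymethyl)-4-methoxybenzoate | COC(=O)c1c(O)c(CO)c(OC)cc1C(OCC)OCC | intermediate
13 | methyl 2,4-dihydroxy-3,6-dimethylbenzoate | COC(=O)c1c(C)cc(O)c(C)c1O | starting material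
14 | methyl 2-hydroxy-4-methoxy-3,6-dimethylbenzoate | COC(=O)c1c(C)cc(OC)c(C)c1O | intermediate
15 | 2-hydroxy-4-methoxy-3,6-dimethylbenzoic acid | OC(=O)c1c(C)cc(OC)c(C)c1O | intermediate
16 | methyl 2-(diethoxymethyl)-6-hydroxy-5-{[(2-hydroxy-4-methoxy-3,6-dimethylbenzoyl)oxy]methyl}-4-methoxybenzoate | COC(=O)c1c(O)c(COC(=O)c2c(C)cc(OC)c(C)c2O)c(OC)cc1C(OCC)OCC | intermediate
17 | methyl 2-formyl-6-hydroxy-5-{[(2-hydroxy-4-methoxy-3,6-dimethylbenzoyl)oxy]methyl}-4-methoxybenzoate (not isolated) | COC(=O)c1c(O)c(COC(=O)c2c(C)cc(OC)c(C)c2O)c(OC)cc1C=O | intermediate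
18 | racemic (3,7-dihydroxy-5-methoxy-1-oxo-1,3-dihydroisobenzofuran-6-yl)methyl 2-hydroxy-4-methoxy-3,6-dimethylbenzoate | COc1cc(C)c(C(=O)OCc2c(OC)cc3c(c2O)C(=O)OC3O)c(O)c1C | intermediate
19 | [(3R)-3-acetoxy-7-hydroxy-5-methoxy-1-oxo-1,3-dihydroisobenzofuran-6-yl]methyl 2-hydroxy-4-methoxy-3,6-dimethylbenzoate | COc1cc(C)c(C(=O)OCc2c(OC)cc3c(c2O)C(=O)O[C@H]3OC(C)=O)c(O)c1C | intermediate
20 | [(3R)-3,7-dihydroxy-5-methoxy-1-oxo-1,3-dihydroisobenzofuran-6-yl]methyl 2-hydroxy-4-methoxy-3,6-dimethylbenzoate | COc1cc(C)c(C(=O)OCc2c(OC)cc3c(c2O)C(=O)O[C@H]3O)c(O)c1C | target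

**Step count and risk**

Total steps: 13. Longest linear sequence: 10 steps (steps 1, 2, 3, 4, 6, 7, 10, 11, 12, 13).

Step 6. What may go wrong: the moisture-sensitive diene may decompose or desilylate faster than it adds to the hindered internal ynoate, or the adduct may lose silanol instead of methanol and so deliver the C7 methyl ether. Fallback (sets out from 5 and 8, returns at 11): an anionic Michael–Dieckmann annulation. The lithium dienolate of 5 (LiN(iPr)2, THF, −78 °C) should add through its γ-carbon to the β-carbon of 8 and give, after protonation, the open-chain diester dimethyl 2-{[(tert-butyldiphenylsilyl)oxy]methyl}-5-(diethoxymethyl)-3-methoxyhepta-2,5-dienedioate F1. NaOMe in MeOH should then deprotonate the doubly allylic CH2 and close ring B by acylation of the vinylogous enolate carbon C7a with the C7 ester, the dienone tautomerising to phenol 11. The C7 oxygen is then the former ester carbonyl oxygen, so a methyl ether cannot arise.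

Step 12. What may go wrong: the depside-sized lactol with two phenols may bind poorly in the lipase, so that acyl transfer is slow or unselective and racemisation does not keep pace. Fallback (sets out from 11, returns at 19): the resolution is moved to the compact phthalide before ring A is attached. Compound 11 with 1 M HCl in THF should give the aldehyde ester methyl 2-formyl-6-hydroxy-4-methoxy-5-{[(tert-butyldiphenylsilyl)oxy]methyl}benzoate F2. LiOH in THF/H2O should saponify F2 with assistance from the hydrate of the neighbouring formyl group, and acidification should close racemic 6-{[(tert-butyldiphenylsilyl)oxy]methyl}-3,7-dihydroxy-5-methoxyisobenzofuran-1(3H)-one F3. The lipase acetylation of step 12 should then give (3R)-6-{[(tert-butyldiphenylsilyl)oxy]methyl}-7-hydroxy-5-methoxy-1-oxo-1,3-dihydroisobenzofuran-3-yl acetate F4. HF·pyridine in THF/pyridine should remove the silyl group to give (3R)-7-hydroxy-6-(hydroxymethyl)-5-methoxy-1-oxo-1,3-dihydroisobenzofuran-3-yl acetate F5, and Mitsunobu esterification of F5 with 15 should deliver 19. This order also spares the finished depside the aqueous acid of step 11.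

Step 13. What may go wrong: the liberated lactol may ring-open to the achiral formyl acid during the alcoholysis or the isolation, so that enantiomeric purity erodes. Fallback (sets out from 18, returns at 20): no chemical release at all. Racemic 18 is resolved directly by preparative enantioselective chromatography on an immobilised polysaccharide phase with supercritical CO2 and an aprotic co-solvent below ambient temperature. The (R)-enantiomer 20 is collected, and the (S)-enantiomer is re-equilibrated with a trace of Et3N and recycled (no new compound, F0).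

**Further compounds**

F1 | step 6 | dimethyl 2-{[(tert-butyldiphenylsilyl)oxy]methyl}-5-(diethoxymethyl)-3-methoxyhepta-2,5-dienedioate (alkene geometries not defined) | COC(=O)C(CO[Si](c1ccccc1)(c1ccccc1)C(C)(C)C)=C(OC)CC(C(OCC)OCC)=CC(=O)OC
F2 | step 12 | methyl 2-formyl-6-hydroxy-4-methoxy-5-{[(tert-butyldiphenylsilyl)oxy]methyl}benzoate | COC(=O)c1c(O)c(CO[Si](c2ccccc2)(c2ccccc2)C(C)(C)C)c(OC)cc1C=O
F3 | step 12 | racemic 6-{[(tert-butyldiphenylsilyl)oxy]methyl}-3,7-dihydroxy-5-methoxyisobenzofuran-1(3H)-one | COc1cc2c(c(O)c1CO[Si](c1ccccc1)(c1ccccc1)C(C)(C)C)C(=O)OC2O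
F4 | step 12 | (3R)-6-{[(tert-butyldiphenylsilyl)oxy]methyl}-7-hydroxy-5-methoxy-1-oxo-1,3-dihydroisobenzofuran-3-yl acetate | COc1cc2c(c(O)c1CO[Si](c1ccccc1)(c1ccccc1)C(C)(C)C)C(=O)O[C@H]2OC(C)=O
F5 | step 12 | (3R)-7-hydroxy-6-(hydroxymethyl)-5-methoxy-1-oxo-1,3-dihydroisobenzofuran-3-yl acetate | COc1cc2c(c(O)c1CO)C(=O)O[C@H]2OC(C)=O
F0 | step 13 | none | none
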